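The left-handed substrate left over in a run, set against the right-handed substrate left over, gives the product excess, so the reckoning starts from these two leftovers.

common to all: left-handed substrate 0.30 M; right-handed substrate 0.30 M; gas 19 mM (held); precatalyst 0.48 mM

| flask | free catalyst | impurity | remark | time |
|---|---|---|---|---|
| blue | 3 mM | 1.5 mM | run made earlier |  |
| amber | 3 mM | 2.3 mM | run made earlier |  |
| theta | 3.0 mM | 1.2 mM |  | 80 min |
| alpha | 3.0 mM | 2.0 mM |  | 80 min |

- blue (time / min: left-handed product / %, right-handed product / %, left-handed substrate / %): 12.0: 2.6, 1.4, 46.6; 25.0: 7.3, 3.9, 42.8; 30.0: 8.2, 4.0, 42.0; 50.0: 14.0, 7.4, 36.0; 60.0: 16.8, 7.8, 33.4; 80.0: 21.3, 11.3, 28.7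
- amber (time / min: left-handed product / %, right-handed product / %, left-handed substrate / %): 6.00: 1.2, 0.9, 49.2; 10.0: 2.9, 1.3, 47.7; 15.0: 4.4, 2.1, 46.1; 25.0: 6.9, 3.6, 43.1; 30.0: 8.4, 4.1, 41.1; 50.0: 14.4, 6.9, 35.1; 80.0: 21.8, 10.9, 28.4

(scatter of a reading: 0.3 percentage points)

- free catalyst is single-handed; left-handed substrate and right-handed substrate are mirror images of each other, charged as a racemate, each of them at the stated concentration
- at the start none of the gas is in solution
- an excess is the difference of the two amounts in percent of their sum
- an excess is below zero if the other one leads

1. which one finishes higher in excess of left-handed product over right-handed product in the product ("neither" within 2 percentage points) (theta / alpha / neither)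
2. excess of left-handed product over right-handed product in the product at the end, theta
3. excess of left-handed product over right-handed product in the product at the end, alpha

Does each product come from its own substrate? In the blue run at 80.0 min, left-handed substrate and left-handed product add up to 50.0%, the charge of that substrate. The unread right-handed substrate is therefore taken as its charge less the right-handed product.

How much faster does the left-handed substrate go? Let a and b be the fractions left of the left-handed and right-handed substrate. At that time ln a/ln b is 2.17 in the blue run and 2.30 in the amber run. Their mean, 2.23, is the selectivity factor s, the logarithm of the fraction left of the left-handed substrate over that of the right-handed substrate. Like a reactivity ratio, it gives the composition drift at any speed, while both substrates meet the same catalyst and reagent and neither turns into the other.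

Does the impurity matter? From 1.5 mM to 2.3 mM, the part reacted goes from 32.6% to 32.7%. Alpha lies inside that range, while theta lies below it and is an extrapolation. With b at 77.8% and a equal to b to the power s, the difference of what has reacted of each substrate over its sum is 31.8% for both flasks.

The forecast says neither, with 32% for theta and 32% for alpha. Of a threshold in the impurity below the tested range it says that one “can't be excluded, but that is speculation”.

The flasks give neither: 32.2% for theta and 32.2% for alpha.

    reagent + free catalyst + right-handed substrate → free catalyst + right-handed product (k = 7100 /M²/h)
    gas ⇌ reagent, rate k2*(csat - [reagent]) (kL = 15.0 /h)
    precatalyst → racemization catalyst (k = 0.290 /h)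
    reagent + free catalyst + left-handed substrate → free catalyst + left-handed product (k = 16000 /M²/h)
    racemization catalyst + impurity → spent catalyst (k = 11000 /M/h)
    left-handed substrate + racemization catalyst ⇌ right-handed substrate + racemization catalyst, rate k6*[racemization catalyst]*[left-handed substrate] forward; the back reaction follows from the equilibrium constant (k = 63.0 /M/h)

The step that carried the weight was a constant s: the turning of left-handed into right-handed substrate makes no difference to theta's excess. Alpha keeps 78% of its right-handed substrate, which s turns into 31.8%. The time allowed is the main reason for the excess: alpha's 32.2% at 80 min becomes 0.572% when the flask is left ten times as long.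

The neighbour of alpha charged with 0.012 M of free catalyst keeps 64% of its right-handed substrate, for which s gives 27.3%. That flask gives 27.7%.

The earlier runs and the new flask stem from a simulated flask on assumed constants, noise included.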